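The data stem from a simulated flask with made-up constants.

| flask | Z | L | remark | time |
|---|---|---|---|---|
| theta | 0.090 M | 0.95 equiv | run made earlier |  |
| alpha | 0.36 M | 0.95 equiv | run made earlier |  |
| delta | 0.18 M | 1.4 equiv | run made earlier |  |
| noon | 0.18 M | 0.950 equiv |  | 25 h |
| midnight | 0.18 M | 0.950 equiv |  | 30 h |

| run | time / h | Q / % | D / % | X / % | Z / % | E / % |
|---|---|---|---|---|---|---|
| theta | 1.33 | 22.8 | 0 | 2.6 | 75.1 | 0 |
| theta | 3.00 | 42.0 | 1.7 | 1.2 | 54.3 | 0.2 |
| theta | 6.00 | 61.2 | 0 | 6.0 | 29.0 | 1.2 |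
| theta | 15.0 | 64.8 | 3.9 | 22.1 | 4.8 | 6.3 |
| alpha | 2.00 | 28.9 | 0.9 | 2.6 | 67.1 | 0.3 |
| alpha | 5.00 | 45.7 | 2.9 | 16.1 | 34.8 | 2.0 |
| alpha | 10.0 | 47.8 | 2.4 | 36.7 | 14.4 | 3.7 |
| alpha | 15.0 | 40.0 | 4.8 | 49.5 | 4.5 | 2.9 |
| delta | 2.00 | 30.0 | 0 | 2.5 | 66.6 | 0 |
| delta | 5.00 | 48.5 | 1.0 | 11.2 | 37.5 | 0.7 |
| delta | 10.0 | 50.4 | 1.7 | 31.3 | 12.1 | 2.3 |
| delta | 15.0 | 43.0 | 4.3 | 45.0 | 4.5 | 2.8 |

(each reading ± 1 percentage point)

1. which of these there is most of at the end, counted by the Z in it, noon (E / X / D / Q)
2. which of these there is most of at the end, counted by the Z in it, midnight (E / X / D / Q)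
3. final amount of the leader among these, as a percentage of the Z charged, in noon
4. final amount of the leader among these, as a percentage of the Z charged, in midnight

Start from the constants. In the alpha run the readings of Z give a lifetime τ of 4.81 h, and at 15.0 h the theta run holds 4.8% of Z against 4.5% in alpha, though theta was charged at a quarter of alpha's concentration. So take τ as an induction time, and take L + Q, a second-order step, to run after it on concentration times time. Call the delayed dose W the Z concentration c times (t − τ); for noon W is 218 M·min. At equal equivalents, take equal W to mean roughly equal X, and take the odds of X, X over the rest of the Z charged, to grow in proportion to W.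

Turn the settings one by one. Concentration: from theta to alpha at 15.0 h, W goes from 55.0 M·min to 220 M·min, and the readings of X go from 22.1% to 49.5%. Equivalents: delta at 15.0 h has W 110 M·min, about the same as alpha at 10.0 h with 112 M·min, yet holds 45.0% of X against 36.7%. So alpha, with noon's equivalents, is the reference. Time: noon's W is nearly alpha's last, so you expect 49.5% of X, ahead of Q at 40.0%. Midnight's W of 272 M·min scales the odds up, and those odds give 54.8% of X.

The forecast names X at both times, with 49% at noon and 53% at midnight, on the ground that “X growth fits rate = k[Q][L]”. Your midnight figure stands higher than its midnight figure.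

Noon gives X in the lead with 47.8%, and midnight gives X in the lead with 52.3%. At noon X leads Q by 5.9 percentage points. The reckoning from W of 218 M·min stood 1.7 points above noon's X, and the one from 272 M·min stood 2.5 points above midnight's X.

    Z → Q (k = 0.00340 /min)
    L + Q → X (k = 0.00560 /M/min)
    Q ⇌ E (K = 0.110, k = 3.20 × 10⁻⁴ /min)
    L + E → D (k = 0.0120 /M/min)
    D → J (k = 3.90 × 10⁻⁴ /min)

Noon read at 10 h has W 56.0 M·min, close to theta's last, so you expect 22.1% of X. The flask gives 22.5%.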